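**Strategy.** Ring C of the flavanone is disconnected at C2–C3. In the precursor, C3 and C4 are a diazoacetyl group on ring A, and C2 is the methylene of an aryl benzyl ether (O1–CH2) that links ring A to the finished, enantiopure trans-dihydrobenzofuran. A chiral dirhodium tetracarboxylate turns the diazoketone into a carbenoid that inserts into one benzylic C–H bond, which closes ring C and sets C2 in one operation. The step exploits that C2 is benzylic to ring B, para to the dihydrofuran oxygen, and bonded to O1, so its C–H bonds are hydridic and stand in a 1,6-relationship to the carbenoid carbon. The dihydrobenzofuran comes from an earlier aryldiazoacetate C–H insertion.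

Key step: step 12

Remark on numbering: flavanone numbering is used for ring C (O1, C2, C3, C4, C4a, C8a); ring A is the phloroglucinol ring and ring B is the benzo ring of the dihydrobenzofuran.
Assumption: compounds 1, 2 and 12 are taken as purchasable, and the (S)-configured dirhodium catalyst of step 5 is taken to give the configurations drawn; if that insertion showed the opposite sense, the enantiomeric catalyst would be used and nothing else would change. In step 12 the ligand enantiomer is taken to be the one that delivers the (2S) flavanone.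
Catalysts: Rh2(S-PTTL)4 = dirhodium tetrakis[N-phthaloyl-(S)-tert-leucinate]; Rh2(BSP)4 = dirhodium tetrakis[N-benzenesulfonylprolinate].

**Step 1**
Reactants: 1 methyl 3-bromo-4,5-dihydroxybenzoate; 2 4-(benzyloxy)-3-methoxybenzyl chloride
Product: 3 methyl 3-bromo-4-{[4-(benzyloxy)-3-methoxyphenyl]methoxy}-5-hydroxybenzoate
Conditions: NaHCO3 (1.2 equiv), NaI (cat.), DMF, 40 °C
Reagents that add atoms: none
Why: Williamson etherification in which hydrogen carbonate should ionise only the more acidic 4-OH (para to the ester, ortho to bromine), so that this oxygen is alkylated selectively.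

**Step 2**
Reactants: 3 methyl 3-bromo-4-{[4-(benzyloxy)-3-methoxyphenyl]methoxy}-5-hydroxybenzoate
Product: 4 methyl 3-(benzyloxy)-5-bromo-4-{[4-(benzyloxy)-3-methoxyphenyl]methoxy}benzoate
Conditions: BnBr, K2CO3, DMF, rt
Reagents that add atoms: benzyl bromide, BrCc1ccccc1
Why: Williamson benzylation of the remaining phenol, which masks the future C7 hydroxyl of the dihydrobenzofuran through both carbenoid steps.

**Step 3**
Reactants: 4 methyl 3-(benzyloxy)-5-bromo-4-{[4-(benzyloxy)-3-methoxyphenyl]methoxy}benzoate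
Product: 5 methyl 3-(benzyloxy)-4-{[4-(benzyloxy)-3-methoxyphenyl]methoxy}-5-(2-methoxy-2-oxoethyl)benzoate
Conditions: BrZnCH2CO2Me (1.5 equiv, separately prepared THF solution), Pd(dba)2 (2 mol %), P(t-Bu)3 (2 mol %), THF, rt
Reagents that add atoms: bromo(2-methoxy-2-oxoethyl)zinc, COC(=O)C[Zn]Br
Why: Palladium-catalysed α-arylation of an ester as its zinc enolate (Reformatsky reagent, Negishi-type coupling), which needs no strong base and should tolerate the methyl benzoate and the ortho-alkoxy group.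

**Step 4**
Reactants: 5 methyl 3-(benzyloxy)-4-{[4-(benzyloxy)-3-methoxyphenyl]methoxy}-5-(2-methoxy-2-oxoethyl)benzoate
Product: 6 methyl 3-(benzyloxy)-4-{[4-(benzyloxy)-3-methoxyphenyl]methoxy}-5-(1-diazo-2-methoxy-2-oxoethyl)benzoate
Conditions: 4-acetamidobenzenesulfonyl azide, DBU, MeCN, 0 °C to rt
Reagents that add atoms: 4-acetamidobenzenesulfonyl azide, CC(=O)Nc1ccc(cc1)S(=O)(=O)N=[N+]=[N-]
Why: Regitz diazo transfer to the benzylic, ester-activated methylene gives the donor/acceptor diazo ester, while the non-enolisable benzoate is untouched.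

**Step 5**
Reactants: 6 methyl 3-(benzyloxy)-4-{[4-(benzyloxy)-3-methoxyphenyl]methoxy}-5-(1-diazo-2-methoxy-2-oxoethyl)benzoate
Product: 8 dimethyl (2R,3R)-7-(benzyloxy)-2-[4-(benzyloxy)-3-methoxyphenyl]-2,3-dihydro-1-benzofuran-3,5-dicarboxylate (trans diester), via cis diester 7 (not isolated)
Conditions: Rh2(S-PTTL)4 (1 mol %), toluene, −60 °C; then NaOMe (0.3 equiv), MeOH, 0 °C to rt
Reagents that add atoms: none
Why: Enantioselective intramolecular 1,5 C–H insertion of the aryldiazoacetate-derived rhodium carbenoid into the adjacent benzylic ether C–H bond, in which the chiral carboxylate catalyst selects the hydrogen that leads to (2R) and gives the cis ester, and methoxide then epimerises the enolisable C3 to the more stable trans diester without touching C2.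

**Step 6**
Reactants: 8 dimethyl (2R,3R)-7-(benzyloxy)-2-[4-(benzyloxy)-3-methoxyphenyl]-2,3-dihydro-1-benzofuran-3,5-dicarboxylate
Product: 9 methyl (2R,3S)-7-(benzyloxy)-2-[4-(benzyloxy)-3-methoxyphenyl]-3-(hydroxymethyl)-2,3-dihydro-1-benzofuran-5-carboxylate
Conditions: LiBH4 (1.5 equiv), THF, 0 °C to rt
Reagents that add atoms: none
Why: Chemoselective hydride reduction, in which LiBH4 should reduce the aliphatic, α-aryl β-alkoxy ester much faster than the electron-rich conjugated methyl benzoate; neither stereocentre is involved.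

**Step 7**
Reactants: 9 methyl (2R,3S)-7-(benzyloxy)-2-[4-(benzyloxy)-3-methoxyphenyl]-3-(hydroxymethyl)-2,3-dihydro-1-benzofuran-5-carboxylate
Product: 10 methyl (2R,3S)-7-(benzyloxy)-2-[4-(benzyloxy)-3-methoxyphenyl]-3-{[(tert-butyldimethylsilyl)oxy]methyl}-2,3-dihydro-1-benzofuran-5-carboxylate
Conditions: t-BuMe2SiCl, imidazole, DMF, rt
Reagents that add atoms: tert-butyldimethylsilyl chloride, CC(C)(C)[Si](C)(C)Cl
Why: Standard silylation of the primary alcohol, which must be masked for the Mitsunobu coupling and for the second carbenoid step.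

**Step 8**
Reactants: 10 methyl (2R,3S)-7-(benzyloxy)-2-[4-(benzyloxy)-3-methoxyphenyl]-3-{[(tert-butyldimethylsilyl)oxy]methyl}-2,3-dihydro-1-benzofuran-5-carboxylate
Product: 11 [(2R,3S)-7-(benzyloxy)-2-[4-(benzyloxy)-3-methoxyphenyl]-3-{[(tert-butyldimethylsilyl)oxy]methyl}-2,3-dihydro-1-benzofuran-5-yl]methanol
Conditions: i-Bu2AlH (2.5 equiv), CH2Cl2, −78 °C; Rochelle salt work-up
Reagents that add atoms: none
Why: Ester reduction with i-Bu2AlH gives the benzylic alcohol, and the silyl and benzyl ethers are inert to the hydride.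

**Step 9**
Reactants: 12 1-(2,4,6-trihydroxyphenyl)ethan-1-one
Product: 13 1-[2-hydroxy-4,6-bis(triisopropylsilyloxy)phenyl]ethan-1-one
Conditions: i-Pr3SiCl (2.1 equiv), imidazole, DMF, 0 °C to rt
Reagents that add atoms: triisopropylsilyl chloride, CC(C)[Si](Cl)(C(C)C)C(C)C
Why: Silylation of the two more accessible phenols, because the last ortho-hydroxyl is held in a hydrogen bond to the ketone and resists the bulky silyl chloride; the TIPS ether at the future C5 offers no C–H bond next to oxygen to the later carbenoid.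

**Step 10**
Reactants: 11 [(2R,3S)-7-(benzyloxy)-2-[4-(benzyloxy)-3-methoxyphenyl]-3-{[(tert-butyldimethylsilyl)oxy]methyl}-2,3-dihydro-1-benzofuran-5-yl]methanol; 13 1-[2-hydroxy-4,6-bis(triisopropylsilyloxy)phenyl]ethan-1-one
Product: 14 1-[2-{[(2R,3S)-7-(benzyloxy)-2-[4-(benzyloxy)-3-methoxyphenyl]-3-{[(tert-butyldimethylsilyl)oxy]methyl}-2,3-dihydro-1-benzofuran-5-yl]methoxy}-4,6-bis(triisopropylsilyloxy)phenyl]ethan-1-one
Conditions: PPh3, DIAD, THF, 0 °C to rt
Reagents that add atoms: none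
Why: Mitsunobu etherification of a primary benzylic alcohol with an acidic phenol under neutral conditions that spare the aryl silyl ethers; no stereocentre is involved.

**Step 11**
Reactants: 14 1-[2-{[(2R,3S)-7-(benzyloxy)-2-[4-(benzyloxy)-3-methoxyphenyl]-3-{[(tert-butyldimethylsilyl)oxy]methyl}-2,3-dihydro-1-benzofuran-5-yl]methoxy}-4,6-bis(triisopropylsilyloxy)phenyl]ethan-1-one
Product: 16 2-diazo-1-[2-{[(2R,3S)-7-(benzyloxy)-2-[4-(benzyloxy)-3-methoxyphenyl]-3-{[(tert-butyldimethylsilyl)oxy]methyl}-2,3-dihydro-1-benzofuran-5-yl]methoxy}-4,6-bis(triisopropylsilyloxy)phenyl]ethan-1-one, via trifluoroacetyl diketone 15 (not isolated)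
Conditions: LiN(SiMe3)2, THF, −78 °C; CF3CO2CH2CF3; then MsN3, Et3N, H2O (1 equiv), MeCN, rt
Reagents that add atoms: methanesulfonyl azide, CS(=O)(=O)N=[N+]=[N-]
Why: Detrifluoroacetylative diazo transfer, in which the kinetic lithium enolate of the methyl ketone is trifluoroacetylated and the activated diketone takes up the diazo group with loss of the trifluoroacetyl group.

**Step 12**
Reactants: 16 2-diazo-1-[2-{[(2R,3S)-7-(benzyloxy)-2-[4-(benzyloxy)-3-methoxyphenyl]-3-{[(tert-butyldimethylsilyl)oxy]methyl}-2,3-dihydro-1-benzofuran-5-yl]methoxy}-4,6-bis(triisopropylsilyloxy)phenyl]ethan-1-one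
Product: 17 (2S)-2-[(2R,3S)-7-(benzyloxy)-2-[4-(benzyloxy)-3-methoxyphenyl]-3-{[(tert-butyldimethylsilyl)oxy]methyl}-2,3-dihydro-1-benzofuran-5-yl]-5,7-bis(triisopropylsilyloxy)-2,3-dihydro-4H-chromen-4-one
Conditions: Rh2(BSP)4 (2 mol %; ligand antipode chosen to give 17), CH2Cl2, slow addition of 16 at high dilution, 0 °C to rt
Reagents that add atoms: none
Why: The chiral dirhodium tetracarboxylate (divalent rhodium) expels N2 from the diazoketone to give an electrophilic rhodium carbenoid at the future C3, which inserts into one of the two diastereotopic C–H bonds of the O1–CH2 group through a three-centre, hydride-transfer-like transition state and so forms the C3–C2 bond. The closest known reaction type is the dirhodium-catalysed intramolecular C–H insertion of 2-alkoxyaryl α-diazoketones to chroman-4-ones, which is also known in enantioselective form with N-arylsulfonylprolinate catalysts. Ring C closes in the 1,6-insertion mode through a six-membered transition state that holds C3, C4, C4a, C8a, O1 and C2. The insertion goes with retention at carbon, so C2 is set by which hydrogen is replaced, and the chiral carboxylate ligands are expected to direct the carbenoid to the pro-S hydrogen and give (2S); the dihydrobenzofuran stereocentres are too far away to help or to interfere. The step needs insertion to win over attack of the carbenoid on the ether oxygen O1 (oxonium ylide, then 1,2-shift of the benzyl group) and over attack at any other C–H bond. This is secured by the hydridic character of the target C–H bonds (benzylic, next to O1, para to the dihydrofuran oxygen), by the low basicity of O1 as an aryl ether conjugated to the acyl-bearing ring A, by the use of a rhodium carboxylate instead of a copper catalyst, by slow addition at high dilution, and by the TIPS ether at C5, which has no C–H bond next to oxygen.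

**Step 13**
Reactants: 17 (2S)-2-[(2R,3S)-7-(benzyloxy)-2-[4-(benzyloxy)-3-methoxyphenyl]-3-{[(tert-butyldimethylsilyl)oxy]methyl}-2,3-dihydro-1-benzofuran-5-yl]-5,7-bis(triisopropylsilyloxy)-2,3-dihydro-4H-chromen-4-one
Product: 18 (2S)-2-[(2R,3S)-7-(benzyloxy)-2-[4-(benzyloxy)-3-methoxyphenyl]-3-(hydroxymethyl)-2,3-dihydro-1-benzofuran-5-yl]-5,7-dihydroxy-2,3-dihydro-4H-chromen-4-one
Conditions: Bu4NF, AcOH (1.5 equiv per fluoride), THF, 0 °C to rt
Reagents that add atoms: none
Why: Fluoride cleaves the two aryl TIPS ethers and the primary TBS ether, and the acetic acid buffer keeps the freed phenols protonated so that the flavanone cannot open to the chalcone and C2 is not scrambled.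

**Step 14**
Reactants: 18 (2S)-2-[(2R,3S)-7-(benzyloxy)-2-[4-(benzyloxy)-3-methoxyphenyl]-3-(hydroxymethyl)-2,3-dihydro-1-benzofuran-5-yl]-5,7-dihydroxy-2,3-dihydro-4H-chromen-4-one
Product: 19 silyhermin B, (2S)-5,7-dihydroxy-2-[(2R,3S)-7-hydroxy-2-(4-hydroxy-3-methoxyphenyl)-3-(hydroxymethyl)-2,3-dihydro-1-benzofuran-5-yl]-2,3-dihydro-4H-chromen-4-one
Conditions: H2 (1 atm), 10% Pd/C, EtOAc–MeOH, rt
Reagents that add atoms: none
Why: Catalytic hydrogenolysis should remove the two aryl benzyl ethers much faster than it attacks the cyclic benzylic C–O bonds of ring C and of the dihydrofuran or the hydrogen-bonded aryl ketone, and it leaves all three stereocentres unchanged.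

**Compound list**

1 | methyl 3-bromo-4,5-dihydroxybenzoate | COC(=O)c1cc(O)c(O)c(Br)c1 | starting material
2 | 4-(benzyloxy)-3-methoxybenzyl chloride | COc1cc(CCl)ccc1OCc1ccccc1 | starting material
3 | methyl 3-bromo-4-{[4-(benzyloxy)-3-methoxyphenyl]methoxy}-5-hydroxybenzoate | COC(=O)c1cc(O)c(OCc2ccc(OCc3ccccc3)c(OC)c2)c(Br)c1 | intermediate
4 | methyl 3-(benzyloxy)-5-bromo-4-{[4-(benzyloxy)-3-methoxyphenyl]methoxy}benzoate | COC(=O)c1cc(OCc2ccccc2)c(OCc2ccc(OCc3ccccc3)c(OC)c2)c(Br)c1 | intermediate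
5 | methyl 3-(benzyloxy)-4-{[4-(benzyloxy)-3-methoxyphenyl]methoxy}-5-(2-methoxy-2-oxoethyl)benzoate | COC(=O)Cc1cc(C(=O)OC)cc(OCc2ccccc2)c1OCc1ccc(OCc2ccccc2)c(OC)c1 | intermediate
6 | methyl 3-(benzyloxy)-4-{[4-(benzyloxy)-3-methoxyphenyl]methoxy}-5-(1-diazo-2-methoxy-2-oxoethyl)benzoate | COC(=O)C(=[N+]=[N-])c1cc(C(=O)OC)cc(OCc2ccccc2)c1OCc1ccc(OCc2ccccc2)c(OC)c1 | intermediate
7 | dimethyl (2R,3S)-7-(benzyloxy)-2-[4-(benzyloxy)-3-methoxyphenyl]-2,3-dihydro-1-benzofuran-3,5-dicarboxylate (cis diester) | COc1cc([C@@H]2Oc3c(OCc4ccccc4)cc(C(=O)OC)cc3[C@@H]2C(=O)OC)ccc1OCc1ccccc1 | intermediate (not isolated)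
8 | dimethyl (2R,3R)-7-(benzyloxy)-2-[4-(benzyloxy)-3-methoxyphenyl]-2,3-dihydro-1-benzofuran-3,5-dicarboxylate (trans diester) | COc1cc([C@@H]2Oc3c(OCc4ccccc4)cc(C(=O)OC)cc3[C@H]2C(=O)OC)ccc1OCc1ccccc1 | intermediate
9 | methyl (2R,3S)-7-(benzyloxy)-2-[4-(benzyloxy)-3-methoxyphenyl]-3-(hydroxymethyl)-2,3-dihydro-1-benzofuran-5-carboxylate | COc1cc([C@@H]2Oc3c(OCc4ccccc4)cc(C(=O)OC)cc3[C@H]2CO)ccc1OCc1ccccc1 | intermediate
10 | methyl (2R,3S)-7-(benzyloxy)-2-[4-(benzyloxy)-3-methoxyphenyl]-3-{[(tert-butyldimethylsilyl)oxy]methyl}-2,3-dihydro-1-benzofuran-5-carboxylate | COc1cc([C@@H]2Oc3c(OCc4ccccc4)cc(C(=O)OC)cc3[C@H]2CO[Si](C)(C)C(C)(C)C)ccc1OCc1ccccc1 | intermediate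
11 | [(2R,3S)-7-(benzyloxy)-2-[4-(benzyloxy)-3-methoxyphenyl]-3-{[(tert-butyldimethylsilyl)oxy]methyl}-2,3-dihydro-1-benzofuran-5-yl]methanol | COc1cc([C@@H]2Oc3c(OCc4ccccc4)cc(CO)cc3[C@H]2CO[Si](C)(C)C(C)(C)C)ccc1OCc1ccccc1 | intermediate
12 | 1-(2,4,6-trihydroxyphenyl)ethan-1-one | CC(=O)c1c(O)cc(O)cc1O | starting material
13 | 1-[2-hydroxy-4,6-bis(triisopropylsilyloxy)phenyl]ethan-1-one | CC(=O)c1c(O)cc(O[Si](C(C)C)(C(C)C)C(C)C)cc1O[Si](C(C)C)(C(C)C)C(C)C | intermediate
14 | 1-[2-{[(2R,3S)-7-(benzyloxy)-2-[4-(benzyloxy)-3-methoxyphenyl]-3-{[(tert-butyldimethylsilyl)oxy]methyl}-2,3-dihydro-1-benzofuran-5-yl]methoxy}-4,6-bis(triisopropylsilyloxy)phenyl]ethan-1-one | COc1cc([C@@H]2Oc3c(OCc4ccccc4)cc(COc4cc(O[Si](C(C)C)(C(C)C)C(C)C)cc(O[Si](C(C)C)(C(C)C)C(C)C)c4C(C)=O)cc3[C@H]2CO[Si](C)(C)C(C)(C)C)ccc1OCc1ccccc1 | intermediate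
15 | 4,4,4-trifluoro-1-[2-{[(2R,3S)-7-(benzyloxy)-2-[4-(benzyloxy)-3-methoxyphenyl]-3-{[(tert-butyldimethylsilyl)oxy]methyl}-2,3-dihydro-1-benzofuran-5-yl]methoxy}-4,6-bis(triisopropylsilyloxy)phenyl]butane-1,3-dione | COc1cc([C@@H]2Oc3c(OCc4ccccc4)cc(COc4cc(O[Si](C(C)C)(C(C)C)C(C)C)cc(O[Si](C(C)C)(C(C)C)C(C)C)c4C(=O)CC(=O)C(F)(F)F)cc3[C@H]2CO[Si](C)(C)C(C)(C)C)ccc1OCc1ccccc1 | intermediate (not isolated)
16 | 2-diazo-1-[2-{[(2R,3S)-7-(benzyloxy)-2-[4-(benzyloxy)-3-methoxyphenyl]-3-{[(tert-butyldimethylsilyl)oxy]methyl}-2,3-dihydro-1-benzofuran-5-yl]methoxy}-4,6-bis(triisopropylsilyloxy)phenyl]ethan-1-one | COc1cc([C@@H]2Oc3c(OCc4ccccc4)cc(COc4cc(O[Si](C(C)C)(C(C)C)C(C)C)cc(O[Si](C(C)C)(C(C)C)C(C)C)c4C(=O)C=[N+]=[N-])cc3[C@H]2CO[Si](C)(C)C(C)(C)C)ccc1OCc1ccccc1 | intermediate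
17 | (2S)-2-[(2R,3S)-7-(benzyloxy)-2-[4-(benzyloxy)-3-methoxyphenyl]-3-{[(tert-butyldimethylsilyl)oxy]methyl}-2,3-dihydro-1-benzofuran-5-yl]-5,7-bis(triisopropylsilyloxy)-2,3-dihydro-4H-chromen-4-one | COc1cc([C@@H]2Oc3c(OCc4ccccc4)cc([C@@H]4CC(=O)c5c(O[Si](C(C)C)(C(C)C)C(C)C)cc(O[Si](C(C)C)(C(C)C)C(C)C)cc5O4)cc3[C@H]2CO[Si](C)(C)C(C)(C)C)ccc1OCc1ccccc1 | intermediate
18 | (2S)-2-[(2R,3S)-7-(benzyloxy)-2-[4-(benzyloxy)-3-methoxyphenyl]-3-(hydroxymethyl)-2,3-dihydro-1-benzofuran-5-yl]-5,7-dihydroxy-2,3-dihydro-4H-chromen-4-one | COc1cc([C@@H]2Oc3c(OCc4ccccc4)cc([C@@H]4CC(=O)c5c(O)cc(O)cc5O4)cc3[C@H]2CO)ccc1OCc1ccccc1 | intermediate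
19 | silyhermin B, (2S)-5,7-dihydroxy-2-[(2R,3S)-7-hydroxy-2-(4-hydroxy-3-methoxyphenyl)-3-(hydroxymethyl)-2,3-dihydro-1-benzofuran-5-yl]-2,3-dihydro-4H-chromen-4-one | COc1cc([C@@H]2Oc3c(O)cc([C@@H]4CC(=O)c5c(O)cc(O)cc5O4)cc3[C@H]2CO)ccc1O | target

**Step count and risks**

Total step count: 14. Longest linear sequence: 13 steps (steps 1 to 8, then 10 to 14); step 9 prepares the ring A fragment.

The three steps most likely to fail:

Step 12 (key step). The carbenoid may be captured by the ether oxygen O1 (ylide formation and 1,2-shift of the benzyl group) faster than it inserts, or the catalyst may discriminate poorly between the two benzylic hydrogens, which would give poor control at C2. The fallback closes ring C at O1–C2 by known chemistry and sets out from 11. Oxidation with MnO2 (CH2Cl2, rt) should give the aldehyde F1. The dilithium salt of 13 (LiN(SiMe3)2, 2.2 equiv, THF, −78 °C) would add to it and give the β-hydroxy ketone F2 as a mixture of carbinol epimers. Intramolecular Mitsunobu etherification (PPh3, DIAD, THF) would then close the pyranone ring and give 17 together with its C2 epimer F3; the two are diastereomers and would be separated by chromatography. The fallback comes back to the route at 17.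

Step 5. Enantioselection in the first insertion may be insufficient, because the extra ortho-benzyloxy group changes the conformation of the reacting ether, and the phenoxide may be lost by β-elimination during the methoxide epimerisation. The fallback sets out from 6 and gives up catalyst control in favour of resolution. Insertion with achiral Rh2(OAc)4 (CH2Cl2, rt) would give the racemic cis diester, that is 7 and its enantiomer, the ent-cis diester F4. Epimerisation with DBU in toluene would then give the racemic trans diester, that is 8 and its enantiomer, the ent-trans diester F5. Preparative chromatography on a chiral stationary phase would deliver 8, where the route is rejoined.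

Step 6. Chemoselectivity between the two methyl esters may be lost, with partial reduction of the aromatic ester. The fallback sets out from 8 and replaces selective reduction by exhaustive reduction and selective oxidation. LiAlH4 (THF, 0 °C) should reduce both esters to the diol F6. MnO2 (CH2Cl2, rt) would oxidise only the benzylic alcohol and give the hydroxy aldehyde F7. Silylation (t-BuMe2SiCl, imidazole, DMF) would give the silyl ether aldehyde F1, the same compound as in the fallback for step 12, and NaBH4 (MeOH, 0 °C) would return 11, where the route is rejoined.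

**Further compounds**

F1 | step 12 | (2R,3S)-7-(benzyloxy)-2-[4-(benzyloxy)-3-methoxyphenyl]-3-{[(tert-butyldimethylsilyl)oxy]methyl}-2,3-dihydro-1-benzofuran-5-carbaldehyde | COc1cc([C@@H]2Oc3c(OCc4ccccc4)cc(C=O)cc3[C@H]2CO[Si](C)(C)C(C)(C)C)ccc1OCc1ccccc1
F2 | step 12 | 3-[(2R,3S)-7-(benzyloxy)-2-[4-(benzyloxy)-3-methoxyphenyl]-3-{[(tert-butyldimethylsilyl)oxy]methyl}-2,3-dihydro-1-benzofuran-5-yl]-3-hydroxy-1-[2-hydroxy-4,6-bis(triisopropylsilyloxy)phenyl]propan-1-one (mixture of carbinol epimers) | COc1cc([C@@H]2Oc3c(OCc4ccccc4)cc(C(O)CC(=O)c4c(O)cc(O[Si](C(C)C)(C(C)C)C(C)C)cc4O[Si](C(C)C)(C(C)C)C(C)C)cc3[C@H]2CO[Si](C)(C)C(C)(C)C)ccc1OCc1ccccc1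
F3 | step 12 | (2R)-2-[(2R,3S)-7-(benzyloxy)-2-[4-(benzyloxy)-3-methoxyphenyl]-3-{[(tert-butyldimethylsilyl)oxy]methyl}-2,3-dihydro-1-benzofuran-5-yl]-5,7-bis(triisopropylsilyloxy)-2,3-dihydro-4H-chromen-4-one (C2 epimer of 17) | COc1cc([C@@H]2Oc3c(OCc4ccccc4)cc([C@H]4CC(=O)c5c(O[Si](C(C)C)(C(C)C)C(C)C)cc(O[Si](C(C)C)(C(C)C)C(C)C)cc5O4)cc3[C@H]2CO[Si](C)(C)C(C)(C)C)ccc1OCc1ccccc1
F4 | step 5 | dimethyl (2S,3R)-7-(benzyloxy)-2-[4-(benzyloxy)-3-methoxyphenyl]-2,3-dihydro-1-benzofuran-3,5-dicarboxylate (enantiomer of 7) | COc1cc([C@H]2Oc3c(OCc4ccccc4)cc(C(=O)OC)cc3[C@H]2C(=O)OC)ccc1OCc1ccccc1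
F5 | step 5 | dimethyl (2S,3S)-7-(benzyloxy)-2-[4-(benzyloxy)-3-methoxyphenyl]-2,3-dihydro-1-benzofuran-3,5-dicarboxylate (enantiomer of 8) | COc1cc([C@H]2Oc3c(OCc4ccccc4)cc(C(=O)OC)cc3[C@@H]2C(=O)OC)ccc1OCc1ccccc1
F6 | step 6 | [(2R,3S)-7-(benzyloxy)-2-[4-(benzyloxy)-3-methoxyphenyl]-2,3-dihydro-1-benzofuran-3,5-diyl]dimethanol | COc1cc([C@@H]2Oc3c(OCc4ccccc4)cc(CO)cc3[C@H]2CO)ccc1OCc1ccccc1
F7 | step 6 | (2R,3S)-7-(benzyloxy)-2-[4-(benzyloxy)-3-methoxyphenyl]-3-(hydroxymethyl)-2,3-dihydro-1-benzofuran-5-carbaldehyde | COc1cc([C@@H]2Oc3c(OCc4ccccc4)cc(C=O)cc3[C@H]2CO)ccc1OCc1ccccc1
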